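Locants: ring A carbons are counted from the methyl-bearing carbon and always named with the ring (carbon 1 CH3, carbon 2 H, carbon 3 OH, carbon 4 CO2H, carbon 5 the diaryl ether oxygen, carbon 6 the depsidone C=O); ring B carries B1 (ester O), B2 CH2OH, B3 OH, B4 (phthalide C=O), B5 (phthalide CH2) and B6 (ether O).
Cuts, in retrosynthetic order: the benzyl groups on the oxygen at carbon 3 and on the carboxyl at carbon 4 of ring A; the B4–C(=O) and C(=O)–OCH2(B5) bonds of the phthalide (back to B4–Br, CO and a free B5 CH2OH); B4–Br and B3–O; the ester bond between the carbonyl on carbon 6 of ring A and the B1 oxygen; the ether bond between carbon 5 of ring A and the B6 oxygen.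
Enabling feature: B4 lies between the B3 hydroxyl and the B5 CH2–O carbon and is the last open carbon of ring B once B2 and B5 both carry hydroxymethyl groups, so a palladium acyl formed there has only the B5 alcohol within reach of a five-membered closure.
Forward: ring B fragment 6 and ring A fragment 13 are joined by SNAr (ether bond from carbon 5 of ring A to the B6 oxygen); the seven-membered depsidone ring closes second (steps 11–13); B3–Br becomes B3–OH, B4 is brominated, and the phthalide ring closes last by carbonylation; hydrogenolysis finishes.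
Stereochemistry: the target has no stereocentre; what must be controlled is the ring B pattern, fixed by bromination para to the only free catechol hydroxyl (step 5) and ortho to the B3 phenol (step 15).

Key step: step 17

Remark on the chemistry: carbon 2 of ring A is activated by the oxygens on carbons 3 and 5 of that ring, so ring B is not brominated as a fully protected depsidone; its pattern is set through free phenols, one before and one after the rings are joined.
Abbreviations: TBS = tert-butyldimethylsilyl, Bn = benzyl, pin = pinacolato.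

Step 1
Reactants: 1 2,3-dihydroxyterephthalic acid
Product: 2 dimethyl 2,3-dihydroxyterephthalate
Conditions: MeOH, H2SO4 (cat.), reflux
Reagents that add atoms: methanol CO
Why: Fischer esterification in excess methanol converts both salicylic-type acids while the phenols stay untouched.

Step 2
Reactants: 2 dimethyl 2,3-dihydroxyterephthalate
Product: 3 dimethyl 2-(allyloxy)-3-hydroxyterephthalate
Conditions: allyl bromide (1.0 equiv), K2CO3 (1.0 equiv), DMF, 40 °C
Reagents that add atoms: allyl bromide C=CCBr
Why: Williamson etherification with one equivalent of base and halide mono-alkylates the symmetric catechol (both hydroxyls are equivalent, so only one mono-ether can form), and the remaining phenol stays chelated to its ortho ester, which slows a second alkylation.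

Step 3
Reactants: 3 dimethyl 2-(allyloxy)-3-hydroxyterephthalate
Product: 4 2-(allyloxy)-3,6-bis(hydroxymethyl)phenol
Conditions: LiAlH4, THF, 0 °C → rt; aq. potassium sodium tartrate
Reagents that add atoms: none
Why: Hydride reduction of both esters by LiAlH4 is the standard conversion of salicylates into salicyl alcohols, and the allyl ether is inert to it.

Step 4
Reactants: 4 2-(allyloxy)-3,6-bis(hydroxymethyl)phenol
Product: 5 2-(allyloxy)-3,6-bis(TBS-oxymethyl)phenol
Conditions: TBSCl (2.2 equiv), imidazole, DMF, 0 °C
Reagents that add atoms: tert-butyldimethylsilyl chloride CC(C)(C)[Si](C)(C)Cl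
Why: Silylation with TBSCl/imidazole takes the two primary benzylic alcohols much faster than the phenol, which is flanked by two ortho substituents.

Step 5
Reactants: 5 2-(allyloxy)-3,6-bis(TBS-oxymethyl)phenol
Product: 6 2-(allyloxy)-4-bromo-3,6-bis(TBS-oxymethyl)phenol
Conditions: NBS (1.0 equiv), MeCN, −20 °C → 0 °C
Reagents that add atoms: N-bromosuccinimide O=C1CCC(=O)N1Br
Why: Electrophilic aromatic bromination of a 2-alkoxyphenol goes para to the free hydroxyl in preference to para to the ether oxygen, so bromine enters at the carbon that becomes B3, para to the future B6 oxygen.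

Step 6
Reactants: 7 3-fluoro-5-methylphenol
Product: 8 1-(benzyloxy)-3-fluoro-5-methylbenzene
Conditions: BnBr, K2CO3, DMF, rt
Reagents that add atoms: benzyl bromide BrCc1ccccc1
Why: Williamson etherification of a simple phenol with a benzylic halide.

Step 7
Reactants: 8 1-(benzyloxy)-3-fluoro-5-methylbenzene
Product: 10 benzyl 2-(benzyloxy)-6-fluoro-4-methylbenzoate, via aryllithium 9 (not isolated)
Conditions: n-BuLi, THF, −78 °C; then cannulated into ClCO2Bn, THF, −78 °C → rt
Reagents that add atoms: benzyl chloroformate O=C(Cl)OCc1ccccc1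
Why: Directed ortho-metalation removes the most acidic ring hydrogen, between fluorine and the ether oxygen, at a temperature that suppresses benzylic deprotonation, and inverse addition to the chloroformate gives the ester without ketone formation.

Step 8
Reactants: 10 benzyl 2-(benzyloxy)-6-fluoro-4-methylbenzoate
Product: 11 benzyl 6-(benzyloxy)-3-bromo-2-fluoro-4-methylbenzoate
Conditions: NBS, MeCN, rt → 40 °C
Reagents that add atoms: N-bromosuccinimide O=C1CCC(=O)N1Br
Why: Electrophilic aromatic bromination with NBS follows the usual para preference of alkoxyarenes, placing bromine para to the benzyloxy group (between F and CH3, on the future carbon 6 of ring A) rather than at the more hindered ortho site.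

Step 9
Reactants: 11 benzyl 6-(benzyloxy)-3-bromo-2-fluoro-4-methylbenzoate
Product: 13 benzyl 6-(benzyloxy)-2-fluoro-3-formyl-4-methylbenzoate, via arylmagnesium chloride 12 (not isolated)
Conditions: iPrMgCl·LiCl, THF, −15 °C → 0 °C; DMF; aq. NH4Cl
Reagents that add atoms: N,N-dimethylformamide CN(C)C=O
Why: Bromine–magnesium exchange, helped by the ortho fluorine and tolerated by the doubly ortho-substituted benzyl ester, is followed by Bouveault-type formylation of the arylmagnesium with DMF.

Step 10
Reactants: 6 2-(allyloxy)-4-bromo-3,6-bis(TBS-oxymethyl)phenol; 13 benzyl 6-(benzyloxy)-2-fluoro-3-formyl-4-methylbenzoate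
Product: 14 benzyl 2-[2-(allyloxy)-4-bromo-3,6-bis(TBS-oxymethyl)phenoxy]-6-(benzyloxy)-3-formyl-4-methylbenzoate
Conditions: K2CO3, DMF, 70 °C
Reagents that add atoms: none
Why: Nucleophilic aromatic substitution by addition–elimination at a fluoride activated by an ortho formyl and an ortho ester group; since 6 has a single free hydroxyl, the ether oxygen is unambiguously the one para to bromine.

Step 11
Reactants: 14 benzyl 2-[2-(allyloxy)-4-bromo-3,6-bis(TBS-oxymethyl)phenoxy]-6-(benzyloxy)-3-formyl-4-methylbenzoate
Product: 15 2-[2-(allyloxy)-4-bromo-3,6-bis(TBS-oxymethyl)phenoxy]-4-(benzyloxy)-3-[(benzyloxy)carbonyl]-6-methylbenzoic acid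
Conditions: NaClO2, NaH2PO4, 2-methyl-2-butene, t-BuOH/THF/H2O, 0 °C → rt
Reagents that add atoms: sodium chlorite [Na+].[O-]Cl=O
Why: Pinnick oxidation converts the hindered aryl aldehyde into the acid under buffered conditions that leave silyl, allyl and benzyl groups alone, with 2-methyl-2-butene removing the hypochlorous acid.

Step 12
Reactants: 15 2-[2-(allyloxy)-4-bromo-3,6-bis(TBS-oxymethyl)phenoxy]-4-(benzyloxy)-3-[(benzyloxy)carbonyl]-6-methylbenzoic acid
Product: 16 4-(benzyloxy)-3-[(benzyloxy)carbonyl]-2-[4-bromo-2-hydroxy-3,6-bis(TBS-oxymethyl)phenoxy]-6-methylbenzoic acid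
Conditions: Pd(PPh3)4 (cat.), morpholine, THF, rt; dilute acid wash
Reagents that add atoms: none
Why: Tsuji–Trost-type deallylation, in which zerovalent palladium ionises the aryl allyl ether and morpholine takes up the allyl group, while the electron-rich aryl bromide does not undergo oxidative addition with this catalyst at room temperature.

Step 13
Reactants: 16 4-(benzyloxy)-3-[(benzyloxy)carbonyl]-2-[4-bromo-2-hydroxy-3,6-bis(TBS-oxymethyl)phenoxy]-6-methylbenzoic acid
Product: 17 benzyl 3-(benzyloxy)-8-bromo-6,9-bis(TBS-oxymethyl)-1-methyl-11-oxo-11H-dibenzo[b,e][1,4]dioxepine-4-carboxylate (depsidone with Br on B3)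
Conditions: DCC, DMAP (cat.), CH2Cl2 (0.005 M), 0 °C → rt
Reagents that add atoms: none
Why: Carbodiimide (Steglich-type) lactonisation of a 2-(2-hydroxyaryloxy)benzoic acid is the standard closure of the seven-membered depsidone ring; the B1 phenol is the only free hydroxyl and high dilution favours the 7-exo-trig closure.

Step 14
Reactants: 17 depsidone with Br on B3
Product: 19 benzyl 3-(benzyloxy)-8-hydroxy-6,9-bis(TBS-oxymethyl)-1-methyl-11-oxo-11H-dibenzo[b,e][1,4]dioxepine-4-carboxylate (OH on B3), via pinacol boronate 18 (not isolated)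
Conditions: B2pin2, Pd(dppf)Cl2 (cat.), KOAc, 1,4-dioxane, 85 °C; then KHSO5 (as 2KHSO5·KHSO4·K2SO4), acetone/H2O, 0 °C, 10 min
Reagents that add atoms: bis(pinacolato)diboron CC1(C)OB(OC1(C)C)B1OC(C)(C)C(C)(C)O1 (boron of 18); potassium peroxymonosulfate [K+].[O-]S(=O)(=O)OO (oxygen of 19)
Why: Miyaura borylation of the aryl bromide followed by a short, cold oxidation of the aryl boronate with peroxymonosulfate in a mildly acidic medium replaces Br by OH at B3 without hydrolysing the aryl ester or the silyl ethers.

Step 15
Reactants: 19 depsidone with OH on B3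
Product: 20 benzyl 3-(benzyloxy)-7-bromo-8-hydroxy-6,9-bis(TBS-oxymethyl)-1-methyl-11-oxo-11H-dibenzo[b,e][1,4]dioxepine-4-carboxylate (Br on B4)
Conditions: NBS (1.0 equiv), i-Pr2NH (cat.), CH2Cl2, −20 °C
Reagents that add atoms: N-bromosuccinimide O=C1CCC(=O)N1Br
Why: Amine-catalysed NBS bromination is ortho-selective for phenols, and B4 is the only unsubstituted carbon of ring B, far more reactive than carbon 2 of the ester-bearing ring A.

Step 16
Reactants: 20 depsidone with Br on B4 and OH on B3
Product: 21 benzyl 3-(benzyloxy)-7-bromo-8-hydroxy-6,9-bis(hydroxymethyl)-1-methyl-11-oxo-11H-dibenzo[b,e][1,4]dioxepine-4-carboxylate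
Conditions: HF·pyridine, THF/pyridine, 0 °C → rt
Reagents that add atoms: none
Why: Fluoride-mediated desilylation with HF·pyridine cleaves both primary TBS ethers under mildly acidic conditions that spare the depsidone ester, the benzyl groups and the aryl bromide.

Step 17
Reactants: 21 B4-bromo depsidone diol; 22 carbon monoxide
Product: 23 O-benzylconneotricone benzyl ester (phthalide fused at B4/B5)
Conditions: Pd(OAc)2 (5 mol %), Xantphos (6 mol %), CO (1 atm), Et3N, 1,4-dioxane, 80 °C
Reagents that add atoms: none
Why: Pd(OAc)2 is reduced in the flask to zerovalent palladium, which inserts into the B4–Br bond; CO then inserts to give an aroyl–palladium species, the B5 hydroxymethyl oxygen binds and C–O reductive elimination releases the lactone while Et3N takes up HBr. The closest known reaction is the palladium-catalysed carbonylative lactonisation of 2-bromobenzyl alcohols to phthalides. The five-membered ring closes in a 5-exo-trig sense at the acyl carbon, through a six-membered acyl(alkoxo)palladium chelate. No stereocentre is formed. The step needs one of three hydroxyls to capture the acyl group, and geometry secures this: the B3 phenol could only give a four-membered ring and the B2 hydroxymethyl group sits meta to B4. The wide-bite-angle bisphosphine allows insertion into the doubly ortho-substituted bromide at atmospheric CO pressure, and the amine base is mild enough for the depsidone and benzyl esters.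

Step 18
Reactants: 23 O-benzylconneotricone benzyl ester
Product: 24 Conneotricone
Conditions: H2 (1 atm), 10% Pd/C, EtOAc/THF, rt
Reagents that add atoms: none
Why: Catalytic hydrogenolysis cleaves the aryl benzyl ether and the benzyl ester under neutral conditions, where the phthalide, the depsidone ester and the hydroxymethyl group are reduced much more slowly, so the reaction is stopped after uptake of two equivalents of hydrogen.

Compound list
1 | 2,3-dihydroxyterephthalic acid | O=C(O)c1ccc(C(=O)O)c(O)c1O | starting material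
2 | dimethyl 2,3-dihydroxyterephthalate | COC(=O)c1ccc(C(=O)OC)c(O)c1O | intermediate
3 | dimethyl 2-(allyloxy)-3-hydroxyterephthalate | COC(=O)c1ccc(C(=O)OC)c(OCC=C)c1O | intermediate
4 | 2-(allyloxy)-3,6-bis(hydroxymethyl)phenol | OCc1ccc(CO)c(OCC=C)c1O | intermediate
5 | 2-(allyloxy)-3,6-bis{[(tert-butyldimethylsilyl)oxy]methyl}phenol | CC(C)(C)[Si](C)(C)OCc1ccc(CO[Si](C)(C)C(C)(C)C)c(OCC=C)c1O | intermediate
6 | 2-(allyloxy)-4-bromo-3,6-bis{[(tert-butyldimethylsilyl)oxy]methyl}phenol (ring B fragment) | CC(C)(C)[Si](C)(C)OCc1cc(Br)c(CO[Si](C)(C)C(C)(C)C)c(OCC=C)c1O | intermediate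
7 | 3-fluoro-5-methylphenol | Cc1cc(O)cc(F)c1 | starting material
8 | 1-(benzyloxy)-3-fluoro-5-methylbenzene | Cc1cc(F)cc(OCc2ccccc2)c1 | intermediate
9 | [2-(benzyloxy)-6-fluoro-4-methylphenyl]lithium | [Li]c1c(F)cc(C)cc1OCc1ccccc1 | intermediate
10 | benzyl 2-(benzyloxy)-6-fluoro-4-methylbenzoate | Cc1cc(F)c(C(=O)OCc2ccccc2)c(OCc2ccccc2)c1 | intermediate
11 | benzyl 6-(benzyloxy)-3-bromo-2-fluoro-4-methylbenzoate | Cc1cc(OCc2ccccc2)c(C(=O)OCc2ccccc2)c(F)c1Br | intermediate
12 | [4-(benzyloxy)-3-(benzyloxycarbonyl)-2-fluoro-6-methylphenyl]magnesium chloride (LiCl complex) | Cc1cc(OCc2ccccc2)c(C(=O)OCc2ccccc2)c(F)c1[Mg]Cl | intermediate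
13 | benzyl 6-(benzyloxy)-2-fluoro-3-formyl-4-methylbenzoate (ring A fragment) | Cc1cc(OCc2ccccc2)c(C(=O)OCc2ccccc2)c(F)c1C=O | intermediate
14 | benzyl 2-[2-(allyloxy)-4-bromo-3,6-bis(TBS-oxymethyl)phenoxy]-6-(benzyloxy)-3-formyl-4-methylbenzoate | Cc1cc(OCc2ccccc2)c(C(=O)OCc2ccccc2)c(Oc2c(CO[Si](C)(C)C(C)(C)C)cc(Br)c(CO[Si](C)(C)C(C)(C)C)c2OCC=C)c1C=O | intermediate
15 | 2-[2-(allyloxy)-4-bromo-3,6-bis(TBS-oxymethyl)phenoxy]-4-(benzyloxy)-3-[(benzyloxy)carbonyl]-6-methylbenzoic acid | Cc1cc(OCc2ccccc2)c(C(=O)OCc2ccccc2)c(Oc2c(CO[Si](C)(C)C(C)(C)C)cc(Br)c(CO[Si](C)(C)C(C)(C)C)c2OCC=C)c1C(=O)O | intermediate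
16 | 4-(benzyloxy)-3-[(benzyloxy)carbonyl]-2-[4-bromo-2-hydroxy-3,6-bis(TBS-oxymethyl)phenoxy]-6-methylbenzoic acid | Cc1cc(OCc2ccccc2)c(C(=O)OCc2ccccc2)c(Oc2c(CO[Si](C)(C)C(C)(C)C)cc(Br)c(CO[Si](C)(C)C(C)(C)C)c2O)c1C(=O)O | intermediate
17 | benzyl 3-(benzyloxy)-8-bromo-6,9-bis(TBS-oxymethyl)-1-methyl-11-oxo-11H-dibenzo[b,e][1,4]dioxepine-4-carboxylate (Br on B3) | Cc1cc(OCc3ccccc3)c(C(=O)OCc3ccccc3)c2c1C(=O)Oc1c(CO[Si](C)(C)C(C)(C)C)c(Br)cc(CO[Si](C)(C)C(C)(C)C)c1O2 | intermediate
18 | 8-(pinacolatoboryl) analogue of 17 (Bpin on B3) | Cc1cc(OCc3ccccc3)c(C(=O)OCc3ccccc3)c2c1C(=O)Oc1c(CO[Si](C)(C)C(C)(C)C)c(B3OC(C)(C)C(C)(C)O3)cc(CO[Si](C)(C)C(C)(C)C)c1O2 | intermediate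
19 | benzyl 3-(benzyloxy)-8-hydroxy-6,9-bis(TBS-oxymethyl)-1-methyl-11-oxo-11H-dibenzo[b,e][1,4]dioxepine-4-carboxylate (OH on B3) | Cc1cc(OCc3ccccc3)c(C(=O)OCc3ccccc3)c2c1C(=O)Oc1c(CO[Si](C)(C)C(C)(C)C)c(O)cc(CO[Si](C)(C)C(C)(C)C)c1O2 | intermediate
20 | benzyl 3-(benzyloxy)-7-bromo-8-hydroxy-6,9-bis(TBS-oxymethyl)-1-methyl-11-oxo-11H-dibenzo[b,e][1,4]dioxepine-4-carboxylate (Br on B4) | Cc1cc(OCc3ccccc3)c(C(=O)OCc3ccccc3)c2c1C(=O)Oc1c(CO[Si](C)(C)C(C)(C)C)c(O)c(Br)c(CO[Si](C)(C)C(C)(C)C)c1O2 | intermediate
21 | benzyl 3-(benzyloxy)-7-bromo-8-hydroxy-6,9-bis(hydroxymethyl)-1-methyl-11-oxo-11H-dibenzo[b,e][1,4]dioxepine-4-carboxylate | Cc1cc(OCc3ccccc3)c(C(=O)OCc3ccccc3)c2c1C(=O)Oc1c(CO)c(O)c(Br)c(CO)c1O2 | intermediate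
22 | carbon monoxide | [C-]#[O+] | starting material
23 | O-benzylconneotricone benzyl ester (benzyl ether on the ring A phenol, benzyl ester on the ring A carboxyl, phthalide fused at B4/B5) | Cc1cc(OCc3ccccc3)c(C(=O)OCc3ccccc3)c2c1C(=O)Oc1c(CO)c(O)c3c(c1O2)COC3=O | intermediate
24 | Conneotricone | Cc1cc(O)c(C(=O)O)c2c1C(=O)Oc1c(CO)c(O)c3c(c1O2)COC3=O | target

Total: 18 steps. Longest linear sequence: 14 steps (steps 1–5 and 10–18, from 2,3-dihydroxyterephthalic acid); the ring A branch (steps 6–9) joins at step 10.

Steps most likely to fail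

Step 17. Oxidative addition into a bromide flanked by a phenol and a hydroxymethyl group may be slow, so that CO saturates and deactivates the catalyst, and the amine base may promote acyl transfer from the depsidone ester to the free B2 hydroxymethyl group. The fallback sets out from 20, with both silyl ethers still in place. Aryloxycarbonylation with 2,4,6-trichlorophenyl formate, Pd(OAc)2, Xantphos and Et3N in toluene at 80 °C releases CO slowly in the flask and has no free alcohol present. It should give 4-benzyl 7-(2,4,6-trichlorophenyl) 3-(benzyloxy)-8-hydroxy-1-methyl-11-oxo-6,9-bis(TBS-oxymethyl)-11H-dibenzo[b,e][1,4]dioxepine-4,7-dicarboxylate F1. HF·pyridine then removes both silyl groups, and the liberated B5 alcohol should close onto the activated ester with loss of 2,4,6-trichlorophenol, coming back to the route at 23.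

Step 10. Addition of the doubly ortho-substituted phenoxide to the fluorine-bearing carbon may be sterically retarded, leaving time for the phenoxide to attack the benzylic carbon of the ester or for the aldehyde to degrade. The fallback sets out from 4 and moves the C–O coupling ahead of silylation, so that the nucleophile carries small CH2OH groups. NBS in MeCN should brominate 4 para to the phenol and give 2-(allyloxy)-4-bromo-3,6-bis(hydroxymethyl)phenol F2. In the SNAr with 13 (K2CO3, DMF) carbonate deprotonates only the phenol, which should give benzyl 2-[2-(allyloxy)-4-bromo-3,6-bis(hydroxymethyl)phenoxy]-6-(benzyloxy)-3-formyl-4-methylbenzoate F3. Silylation with TBSCl and imidazole comes back to the route at 14.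

Step 8. Bromination may partition between the positions para and ortho to the benzyloxy group, because the neighbouring fluorine deactivates the para site, or it may stall on the ester-deactivated ring. The fallback sets out from 10 and replaces electrophilic substitution by deprotonative metalation: TMPMgCl·LiCl in THF should magnesiate the ring hydrogen next to fluorine, the site amide bases prefer over the one next to an ether oxygen. This gives arylmagnesium 12 directly, and DMF then comes back to the route at 13; this detour makes no new compound (F0).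

Further compounds
F1 | step 17 | 4-benzyl 7-(2,4,6-trichlorophenyl) 3-(benzyloxy)-8-hydroxy-1-methyl-11-oxo-6,9-bis(TBS-oxymethyl)-11H-dibenzo[b,e][1,4]dioxepine-4,7-dicarboxylate | Cc1cc(OCc3ccccc3)c(C(=O)OCc3ccccc3)c2c1C(=O)Oc1c(CO[Si](C)(C)C(C)(C)C)c(O)c(C(=O)Oc3c(Cl)cc(Cl)cc3Cl)c(CO[Si](C)(C)C(C)(C)C)c1O2
F2 | step 10 | 2-(allyloxy)-4-bromo-3,6-bis(hydroxymethyl)phenol | OCc1cc(Br)c(CO)c(OCC=C)c1O
F3 | step 10 | benzyl 2-[2-(allyloxy)-4-bromo-3,6-bis(hydroxymethyl)phenoxy]-6-(benzyloxy)-3-formyl-4-methylbenzoate | Cc1cc(OCc2ccccc2)c(C(=O)OCc2ccccc2)c(Oc2c(CO)cc(Br)c(CO)c2OCC=C)c1C=O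
F0 | step 8 | none | none
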